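Readings and results are simulated from invented constants; scatter was added.

Over the 12 min of larch, the number to watch is one the readings do not show directly.

| flask | starting material | remark | time |
|---|---|---|---|
| midnight | 2 M | run made earlier |  |
| dawn | 1 M | run made earlier |  |
| larch | 2.0 M | everything together in a closed stirred flask, run for 12 min | 12 min |
| oak | 2.0 M | a single well-mixed tank run continuously and read at steady state, 12 min in it on average |  |

| run | time / min | ring / % | open dimer / % | over-reaction product / % |
|---|---|---|---|---|
| midnight | 1.33 | 10.1 | 23.7 | 0 |
| midnight | 3.00 | 12.9 | 21.3 | 0 |
| midnight | 4.00 | 15.9 | 19.0 | 1.4 |
| midnight | 6.00 | 23.6 | 15.9 | 1.8 |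
| midnight | 8.00 | 27.4 | 11.7 | 1.0 |
| dawn | 0.833 | 4.2 | 10.5 | 0 |
| dawn | 1.33 | 7.6 | 14.1 | 0 |
| dawn | 2.50 | 12.2 | 15.1 | 0 |
| dawn | 5.00 | 22.7 | 10.2 | 0.2 |
| dawn | 10.0 | 33.7 | 5.1 | 2.4 |

(readings scatter by 1 percentage point)

- percentages count the starting material that a species holds: one open dimer counts as two
- the stated concentrations are those of everything mixed, before any reaction; amounts are the same in each set-up
- reactions considered so far: ring <-> isomer of the product; starting material <-> dormant form; starting material -> ring; 2 starting material <-> open dimer; ring -> over-reaction product
- the earlier runs were made in a closed, stirred flask

* the set-up with the highest share of ring in all that became ring or open dimer or over-reaction product or isomer of the product, at the outlet or at the end ("none" if the first two lie within 2 percentage points) (larch / oak / none)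
* share of ring in all that became ring or open dimer or over-reaction product or isomer of the product, at the outlet or at the end, larch
* share of ring in all that became ring or open dimer or over-reaction product or isomer of the product, at the outlet or at the end, oak

Start with a balance of the starting material. Each part charged now sits in ring, open dimer or over-reaction product, or else in the unread rest, which we call the pool: free starting material, dormant form and any isomer of the product. In the midnight run, which has the charge of larch, the pool went from 66.2% at 1.33 min to 59.9% at 8.00 min. Dividing the ring gained per minute by the mean pool gives 0.0411 /min. Call this net ring gain per minute per part of pool the pull. The dawn run, at 1 M, reads 0.0439 /min, so I treat the pull as a pseudo-first-order constant.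

For larch, I carry midnight on to 12 min with the pool held at its last reading, which overstates a little, and get ring 37.3%. Keeping the last open dimer and over-reaction product, 12.7%, my share is 74.6%.

At steady state in oak, ring leaves with the outflow as fast as the pull makes it, so ring equals pull times the average 12 min in the tank times pool, a factor of 0.494. I take open dimer and over-reaction product from the 6.00 min midnight row, 17.7%, where the pool was 58.7%, against 55.1% reckoned for the tank. Then the balance gives ring 27.2% and a share of 60.6%, so I expect larch to win.

The forecast says larch, with 78% for larch and 63% for oak, and adds “Backmixing keeps dimer alive.”

The simulation gives larch: 72.1% for larch and 62.9% for oak.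

    ring ⇌ isomer of the product (K = 24.1, k = 0.00322 /min)
    starting material ⇌ dormant form (K = 0.576, k = 0.0970 /min)
    starting material → ring (k = 0.0715 /min)
    2 starting material ⇌ open dimer (K = 0.191 /M, k = 0.119 /M/min)
    ring → over-reaction product (k = 0.0143 /min)

A reading of larch at 5.0 min has a pool of 61.9%, and the end of larch has 52.7%, so the pull adds 16 percentage points of ring between them, and larch itself gains 15 points. In larch, the step from starting material into dormant form had half of its turnover up to 12 min done by 1.65 min, while the step from ring to over-reaction product had 1.7% of its own behind it at 1.20 min. At the end of larch, ring was made 3.77 times faster than used up, each step taken net, with c(starting material) at 0.640 M against 0.796 M in oak, and open dimer at 9.06% against 10.7%.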